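The data stem from a simulated flask for substances that don't exist; noise was put on by code.

An excess of 80% among what is left of Q and D allows 0.111 Q per D: this is the allowed ratio r, one minus the excess over one plus the excess.

1. whether the excess of D over Q among what is left of the two reaches 80% by 1.5 h (yes / no)
2. the highest excess of D over Q among what is left of the two up to 1.5 h

in all of them: Q 0.050 M; D 0.050 M; Z 4.7 mM; J 1.4 mM

| charge | E | G | remark | time |
|---|---|---|---|---|
| south | 0.075 M | 5 mM | the very flask that is asked about, followed so far |  |
| west | 0.075 M | 10 mM | run made earlier |  |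
| flask | 0.0750 M | 5.00 mM |  | 1.5 h |

| run | time / min | D / % | Q / % |
|---|---|---|---|
| south | 4.00 | 52 | 17 |
| south | 6.00 | 49 | 11 |
| south | 10.0 | 52 | 6 |
| south | 15.0 | 49 | 4 |
| south | 25.0 | 49 | 0 |
| south | 50.0 | 50 | 1 |
| west | 4.00 | 51 | 15 |
| west | 12.0 | 50 | 7 |
| west | 20.0 | 49 | 4 |
| west | 30.0 | 48 | 2 |
| west | 50.0 | 50 | 2 |
| west | 60.0 | 49 | 1 |

(standard deviation of a reading: 1.5 percentage points)

- Z is single-handed; Q and D are mirror images of each other, charged as a racemate, each of them at the stated concentration

Q and D went in as a racemate, so the south flask started at one Q per D and excess zero, the zero of my scale. But Z is single-handed, and the south readings show a kinetic resolution: D read 52% at 4.00 min and 50% at 50.0 min, while Q went from 17% to 1%. So I held D at 50%, and the question became when Q reached r times that, 5.56%. Q read 6% at 10.0 min, more than that, and 4% at 15.0 min, less than that, so I answered yes, with the crossing between those readings. The reading at 50.0 min gives an excess of 96.1%, but its Q of 1% carries a scatter of 1.5 percentage points, so I took that excess as a rough reading of the top, not as a bound.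

The forecast also said yes, and put the top higher, at 99%, within 96% to 100%, noting: “No D loss or racemisation is visible”.

The south flask gave yes and 99.9%, from these steps:

    Z + J → Z.J (k = 19400 /M/min)
    E + Z + Q → Z + Ju (k = 1960 /M²/min)
    E + Z + D → Z + Wy (k = 10.5 /M²/min)
    E + G → E.G (k = 93.8 /M/min)
    E ⇌ X (K = 0.970, k = 0.0225 /min)

The south flask crossed at 10.9 min, with D at 49.4% of the Q and D charged, and r puts Q there at 5.48%. The west flask, with twice the G, is held to the same r of 0.111: its Q per D read 0.140 at 12.0 min and 0.0816 at 20.0 min.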